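| flask | Z | D | remark | time |
|---|---|---|---|---|
| east | 32 mM | 192 mM | run made earlier |  |
| north-west | 96 mM | 192 mM | run made earlier |  |
| dawn | 48 mM | 192 mM |  | 10 h |
| autumn | 48 mM | 57.6 mM |  | 10 h |
| midnight | 48 mM | 96.0 mM |  | 10 h |

* which of these holds the largest part of the Z at the end of dawn (G / Z / L)
* which of these holds the largest part of the Z at the end of autumn (G / Z / L)
* which of these holds the largest part of the Z at the end of midnight (G / Z / L)
* how much L is there at the end of autumn, in percent of the Z charged



| run | time / min | L / % |
|---|---|---|
| east | 10.0 | 23.8 |
| east | 20.0 | 12.0 |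
| east | 30.0 | 6.5 |
| east | 60.0 | 1.4 |
| east | 120 | 0 |
| north-west | 10.0 | 29.8 |
| north-west | 20.0 | 17.1 |
| north-west | 30.0 | 10.1 |
| north-west | 60.0 | 2.5 |
| north-west | 120 | 0 |

(readings scatter by 0.5 percentage points)

The time asked, 10 h, stands at the top of a ladder of times, and the rung that can be read is the half-life of L.

On the lowest rung, by the first reading at 10.0 min, L has been made: it stands at 23.8% in east and 29.8% in north-west.

The next rung is the tail half-life of L, the time for L to halve, taken between the readings at 10.0 min and 60.0 min. North-west, with c(Z) 96 mM, gives 14.0 min. East, with c(Z) 32 mM at the same c(D) of 192 mM, gives 12.2 min, which is shorter. Both are readings and carry the scatter of 0.5 percentage points, so the longer one is carried as the cautious choice. By 120 min, L reads 0% in north-west.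

On the top rung, 10 h holds 42.9 such half-lives. That half-life was read at c(D) 192 mM and autumn is charged with 57.6 mM, so the count is carried over to another charge. Since the half-life is short against the time, the reckoning made here commits to L under the scatter at the end of autumn, and the same count stands for dawn and midnight, which share that time. The readings are of L, so this count leaves G against Z open.

The forecast names G for dawn, G for autumn and G for midnight, on the ground that “G should dominate in all three runs”. It puts L in autumn at 1%.

    Z + D → L + J (k = 9.80 M⁻¹ min⁻¹)
    D + L → G + J (k = 3.90 M⁻¹ min⁻¹)
    2 D → X (k = 0.850 M⁻¹ min⁻¹)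
    L → E (k = 0.0610 min⁻¹)
    D → Q (k = 0.280 min⁻¹)

Autumn ends with L at 0% on a count of 42.9 half-lives, while D, the limiting reagent, stands at 0% of its charge. There Z at 44.4% exceeds G at 8.30%, and midnight holds Z at 24.6% against G at 19.3%, where the forecast named G. Dawn holds G at 46.9% against Z at 5.31%, and the forecast named G there. The neighbour of autumn charged with 35 mM of D is read at the same time, so the count carried over is again 42.9 half-lives of 14.0 min: its L stands at 0%, with Z at 61.9% above G at 3.37%.

(The readings are calculated from invented constants.)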